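Everything rests on cutting the N1–C8a bond of both quinolines. This unravels the core to a 1-silyl-3,4-diarylpyrrole whose two dimethoxyphenyl rings each carry an ortho 3-(methoxyimino)prop-1-enyl arm. The cut exploits the benzo ring of each quinoline: of the two carbons flanking C4a, C5 holds the pyrrole and only C8a bears hydrogen, so nitrogen has one place to bond. The C7/C8 oxygens come from a commercial bromoveratraldehyde. A single irradiation turns both alkenes cis, closes two 1-azatrienes and expels two methanols, delivering both pyridine rings at once. Desilylation, N-alkylation with a chiral-pool-derived (S)-1-(3-chloropropyl)-3-methylazecane and ether cleavage finish the synthesis.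

Key step: step 6

Assumption: the bis-enal and the bis-oxime ether are drawn as their all-E isomers. Minor alkene or oxime isomers need not be removed, because the light of the key step interconverts them.

Step 1
Reactants: 1 1-(triisopropylsilyl)-1H-pyrrole
Product: 2 3,4-dibromo-1-(triisopropylsilyl)-1H-pyrrole
Conditions: NBS (2.0 equiv), THF, −78 °C to rt
Reagents that add atoms: N-bromosuccinimide, O=C1CCC(=O)N1Br
Why: Electrophilic aromatic bromination in which the bulky silyl group shields C2 and C5, so both bromine atoms enter the beta positions, as is well established for this pyrrole.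

Step 2
Reactants: 3 2-bromo-4,5-dimethoxybenzaldehyde
Product: 4 4,5-dimethoxy-2-(4,4,5,5-tetramethyl-1,3,2-dioxaborolan-2-yl)benzaldehyde
Conditions: B2pin2 (1.2 equiv), PdCl2(dppf) (3 mol%), KOAc (3 equiv), 1,4-dioxane, 85 °C
Reagents that add atoms: bis(pinacolato)diboron, CC1(C)OB(OC1(C)C)B1OC(C)(C)C(C)(C)O1
Why: Miyaura borylation, in which zerovalent palladium inserts into the aryl–bromine bond and acetate mediates boryl transfer without touching the aldehyde, the pinacol ester being chosen because it resists protodeboronation better than the free ortho-formyl boronic acid.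

Step 3
Reactants: 2 3,4-dibromo-1-(triisopropylsilyl)-1H-pyrrole; 4 4,5-dimethoxy-2-(pinacolboryl)benzaldehyde (2.5 equiv)
Product: 5 2,2'-[1-(triisopropylsilyl)-1H-pyrrole-3,4-diyl]bis(4,5-dimethoxybenzaldehyde)
Conditions: Pd(OAc)2 (5 mol%), SPhos (10 mol%), K3PO4 (4 equiv), toluene–H2O 10:1, 90 °C
Reagents that add atoms: none
Why: Twofold Suzuki–Miyaura coupling, in which the bulky electron-rich biarylphosphine speeds oxidative addition to the electron-rich bromopyrrole and reductive elimination to the crowded biaryl bonds, while the fluoride-free phosphate base leaves the N–Si bond intact.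

Step 4
Reactants: 5 the dialdehyde; 6 (triphenylphosphoranylidene)acetaldehyde (2.6 equiv)
Product: 7 (2E,2'E)-3,3'-{[1-(triisopropylsilyl)-1H-pyrrole-3,4-diyl]bis(4,5-dimethoxy-2,1-phenylene)}bis(prop-2-enal)
Conditions: toluene, 90 °C
Reagents that add atoms: none
Why: Wittig formylolefination with a stabilised, E-selective ylide, which adds one two-carbon unit to each non-enolisable aldehyde when the ylide is kept to a small excess and the reaction is stopped once 5 is consumed.

Step 5
Reactants: 7 the bis-enal; 8 O-methylhydroxylamine hydrochloride (2.5 equiv)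
Product: 9 3,4-bis{4,5-dimethoxy-2-[(1E,3E)-3-(methoxyimino)prop-1-en-1-yl]phenyl}-1-(triisopropylsilyl)-1H-pyrrole
Conditions: NaOAc (3 equiv), EtOH–THF, rt
Reagents that add atoms: none
Why: Oxime ether condensation, which under acetate buffering attacks enals only at the carbonyl carbon, gives mainly the anti (E) aldoxime ether and affects neither the silyl group nor the aryl ethers.

Step 6
Reactants: 9 the bis(O-methyl oxime)
Product: 13 3,4-bis(7,8-dimethoxyquinolin-5-yl)-1-(triisopropylsilyl)-1H-pyrrole, via bis-(1Z,3E) photoisomer 10 (not isolated), via N-methoxy-1,8a-dihydroquinoline 11 (not isolated), via mono-quinoline mono-oxime ether 12 (not isolated)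
Conditions: hν (medium-pressure Hg lamp, Pyrex filter, λ > 290 nm), AcOH (20 mol%), argon-sparged MeCN (2 mM), 20 °C, FEP-tubing flow reactor
Reagents that add atoms: none
Why: Light first equilibrates the alkene and oxime geometries of each arm, and only the (1Z,3E) form, as in 10, places the oxime nitrogen (methoxy group pointing outward) over the hydrogen-bearing ortho carbon. The N1=C2–C3=C4–C4a=C8a azatriene then closes by a six-electron electrocyclisation (conrotatory from the excited state, disrotatory if the Z isomer closes in the ground state) to 11, loss of methanol across N1–C8a, assisted by the trace of acetic acid, makes the first pyridine ring aromatic and the event irreversible, and the same mode of closure on 12 builds the second ring. The closest known reaction type is the photocyclisation of beta-aryl alpha,beta-unsaturated O-alkyl oximes to quinolines, and no stereocentre survives because C8a becomes planar again. Site selectivity is built in, since the other ortho carbon (the future C5) carries the pyrrole, so closure there has no hydrogen to lose and simply reverts. Periselectivity is the real demand: the aryl–C3=C4–aryl triene can only be trapped by an oxidant, hence the rigorous degassing, while closure of pyrrole C2 or C5 onto an alkene would break two aromatic rings and is screened by the isopropyl groups on silicon, which is why the silyl group is kept through this step. High dilution suppresses intermolecular cycloaddition, and the oxime is O-methylated and not O-acylated because aldoxime esters collapse to nitriles or cleave at N–O.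

Step 7
Reactants: 13 the N-silyl bis-quinoline
Product: 14 3,4-bis(7,8-dimethoxyquinolin-5-yl)-1H-pyrrole
Conditions: TBAF (1.1 equiv), THF, 0 °C to rt
Reagents that add atoms: none
Why: Fluoride-induced desilylation driven by the strong Si–F bond, which frees the pyrrole N–H and touches nothing else in the molecule.

Step 8
Reactants: 15 (R)-3-bromo-2-methylpropan-1-ol; 16 1-bromo-6-chlorohexane (2.5 equiv)
Product: 18 (S)-9-chloro-2-methylnonan-1-ol, via 6-chlorohexylmagnesium bromide 17 (not isolated)
Conditions: 16, Mg, THF, 30 °C; then 15, Li2CuCl4 (5 mol%), THF, −20 °C to rt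
Reagents that add atoms: none
Why: Li2CuCl4-catalysed alkyl–alkyl Grignard cross-coupling, in which the first equivalent of 17 only deprotonates the alcohol, the primary bromide reacts far faster than any alkyl chloride, and the chiral-pool stereocentre takes part in no bond change (R becomes S only through the change of priorities).

Step 9
Reactants: 18 (S)-9-chloro-2-methylnonan-1-ol; 19 tert-butyl [(2-nitrophenyl)sulfonyl]carbamate
Product: 20 tert-butyl (S)-(9-chloro-2-methylnonyl)[(2-nitrophenyl)sulfonyl]carbamate
Conditions: PPh3, DIAD, THF, 0 °C to rt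
Reagents that add atoms: none
Why: Fukuyama–Mitsunobu alkylation, in which the strongly acidic N-Boc sulfonamide displaces the activated primary alcohol by SN2 at C1, one carbon away from the stereocentre, while the alkyl chloride is inert.

Step 10
Reactants: 20 the N-Boc sulfonamide
Product: 21 (S)-N-(9-chloro-2-methylnonyl)-2-nitrobenzenesulfonamide
Conditions: TFA, CH2Cl2, 0 °C to rt
Reagents that add atoms: none
Why: Acidolytic Boc cleavage through the tert-butyl cation, which leaves sulfonamide, chloride and stereocentre untouched and exposes the acidic N–H needed for ring closure.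

Step 11
Reactants: 21 the chloro sulfonamide
Product: 22 (S)-3-methyl-1-[(2-nitrophenyl)sulfonyl]azecane
Conditions: Cs2CO3 (3 equiv), n-Bu4NI (30 mol%), MeCN, 70 °C, slow addition of 21 (final 5 mM)
Reagents that add atoms: none
Why: Intramolecular N-alkylation of a 2-nitrobenzenesulfonamide (Fukuyama amine synthesis), a reaction type established for eight- to ten-membered cyclic amines, here aided by full ionisation of the sulfonamide, iodide exchange at the chloride and a low stationary concentration, with the C3 stereocentre remote from the reacting atoms.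

Step 12
Reactants: 22 the N-sulfonyl azecane
Product: 23 (S)-3-methylazecane
Conditions: PhSH (1.3 equiv), K2CO3 (3 equiv), MeCN, 50 °C; acid–base extraction
Reagents that add atoms: none
Why: Fukuyama deprotection, in which thiolate adds to the nitroarene (nucleophilic aromatic substitution through a Meisenheimer complex) and the sulfonyl group leaves as SO2, releasing the secondary amine under mild base.

Step 13
Reactants: 23 (S)-3-methylazecane; 24 1-bromo-3-chloropropane (3 equiv)
Product: 25 (S)-1-(3-chloropropyl)-3-methylazecane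
Conditions: K2CO3, acetone, rt
Reagents that add atoms: none
Why: SN2 N-alkylation that relies on bromide being a much better leaving group than chloride, with the excess of dihalide preventing a second amination.

Step 14
Reactants: 14 3,4-bis(7,8-dimethoxyquinolin-5-yl)-1H-pyrrole; 25 (S)-1-(3-chloropropyl)-3-methylazecane (1.3 equiv)
Product: 27 (S)-1-{3-[3,4-bis(7,8-dimethoxyquinolin-5-yl)-1H-pyrrol-1-yl]propyl}-3-methylazecane, via sodium pyrrolide 26 (not isolated)
Conditions: NaH (1.2 equiv), DMF, 0 °C to rt; then 25, NaI (10 mol%), 50 °C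
Reagents that add atoms: none
Why: SN2 N-alkylation of a pyrrolide anion with iodide catalysis, in which the anion is far more nucleophilic than the neutral quinoline nitrogens and the stereocentre is not involved.

Step 15
Reactants: 27 the tetramethyl ether
Product: 28 5,5'-(1-{3-[(3S)-3-methylazecan-1-yl]propyl}-1H-pyrrole-3,4-diyl)bis(quinoline-7,8-diol)
Conditions: BBr3 (12 equiv), CH2Cl2, −78 °C to rt; MeOH quench; degassed pH 7 buffer work-up under argon
Reagents that add atoms: none
Why: Lewis-acid aryl methyl ether cleavage, in which BBr3 (in excess, because the three basic nitrogens bind it first) activates each ether for SN2 removal of methyl by bromide, a standard unmasking of catechol dimethyl ethers that leaves the pyrrole, deactivated by its two complexed quinolines, and the stereocentre unchanged.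

Compound list
1 | 1-(triisopropylsilyl)-1H-pyrrole | CC(C)[Si](C(C)C)(C(C)C)n1cccc1 | starting material
2 | 3,4-dibromo-1-(triisopropylsilyl)-1H-pyrrole | CC(C)[Si](C(C)C)(C(C)C)n1cc(Br)c(Br)c1 | intermediate
3 | 2-bromo-4,5-dimethoxybenzaldehyde | COc1cc(Br)c(C=O)cc1OC | starting material
4 | 4,5-dimethoxy-2-(4,4,5,5-tetramethyl-1,3,2-dioxaborolan-2-yl)benzaldehyde | COc1cc(B2OC(C)(C)C(C)(C)O2)c(C=O)cc1OC | intermediate
5 | 2,2'-[1-(triisopropylsilyl)-1H-pyrrole-3,4-diyl]bis(4,5-dimethoxybenzaldehyde) | CC(C)[Si](C(C)C)(C(C)C)n1cc(-c2cc(OC)c(OC)cc2C=O)c(-c2cc(OC)c(OC)cc2C=O)c1 | intermediate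
6 | (triphenylphosphoranylidene)acetaldehyde | O=CC=P(c1ccccc1)(c1ccccc1)c1ccccc1 | starting material
7 | (2E,2'E)-3,3'-{[1-(triisopropylsilyl)-1H-pyrrole-3,4-diyl]bis(4,5-dimethoxy-2,1-phenylene)}bis(prop-2-enal) | CC(C)[Si](C(C)C)(C(C)C)n1cc(-c2cc(OC)c(OC)cc2/C=C/C=O)c(-c2cc(OC)c(OC)cc2/C=C/C=O)c1 | intermediate
8 | O-methylhydroxylamine hydrochloride | CON.Cl | starting material
9 | 3,4-bis{4,5-dimethoxy-2-[(1E,3E)-3-(methoxyimino)prop-1-en-1-yl]phenyl}-1-(triisopropylsilyl)-1H-pyrrole | CC(C)[Si](C(C)C)(C(C)C)n1cc(-c2cc(OC)c(OC)cc2/C=C/C=N/OC)c(-c2cc(OC)c(OC)cc2/C=C/C=N/OC)c1 | intermediate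
10 | 3,4-bis{4,5-dimethoxy-2-[(1Z,3E)-3-(methoxyimino)prop-1-en-1-yl]phenyl}-1-(triisopropylsilyl)-1H-pyrrole | CC(C)[Si](C(C)C)(C(C)C)n1cc(-c2cc(OC)c(OC)cc2/C=C\C=N\OC)c(-c2cc(OC)c(OC)cc2/C=C\C=N\OC)c1 | intermediate
11 | 3-(1,7,8-trimethoxy-1,8a-dihydroquinolin-5-yl)-4-{4,5-dimethoxy-2-[(1E,3E)-3-(methoxyimino)prop-1-en-1-yl]phenyl}-1-(triisopropylsilyl)-1H-pyrrole (C8a undefined, lost on aromatisation) | CC(C)[Si](C(C)C)(C(C)C)n1cc(C2=CC(OC)=C(OC)C3N(OC)C=CC=C23)c(-c2cc(OC)c(OC)cc2/C=C/C=N/OC)c1 | intermediate
12 | 3-(7,8-dimethoxyquinolin-5-yl)-4-{4,5-dimethoxy-2-[(1E,3E)-3-(methoxyimino)prop-1-en-1-yl]phenyl}-1-(triisopropylsilyl)-1H-pyrrole | CC(C)[Si](C(C)C)(C(C)C)n1cc(-c2cc(OC)c(OC)c3ncccc23)c(-c2cc(OC)c(OC)cc2/C=C/C=N/OC)c1 | intermediate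
13 | 3,4-bis(7,8-dimethoxyquinolin-5-yl)-1-(triisopropylsilyl)-1H-pyrrole | CC(C)[Si](C(C)C)(C(C)C)n1cc(-c2cc(OC)c(OC)c3ncccc23)c(-c2cc(OC)c(OC)c3ncccc23)c1 | intermediate
14 | 3,4-bis(7,8-dimethoxyquinolin-5-yl)-1H-pyrrole | c1c(-c2cc(OC)c(OC)c3ncccc23)c(-c2cc(OC)c(OC)c3ncccc23)c[nH]1 | intermediate
15 | (R)-3-bromo-2-methylpropan-1-ol | C[C@H](CO)CBr | starting material
16 | 1-bromo-6-chlorohexane | ClCCCCCCBr | starting material
17 | 6-chlorohexylmagnesium bromide | ClCCCCCC[Mg]Br | intermediate
18 | (S)-9-chloro-2-methylnonan-1-ol | C[C@H](CO)CCCCCCCCl | intermediate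
19 | tert-butyl [(2-nitrophenyl)sulfonyl]carbamate | CC(C)(C)OC(=O)NS(=O)(=O)c1ccccc1[N+](=O)[O-] | starting material
20 | tert-butyl (S)-(9-chloro-2-methylnonyl)[(2-nitrophenyl)sulfonyl]carbamate | C[C@H](CN(C(=O)OC(C)(C)C)S(=O)(=O)c1ccccc1[N+](=O)[O-])CCCCCCCCl | intermediate
21 | (S)-N-(9-chloro-2-methylnonyl)-2-nitrobenzenesulfonamide | C[C@H](CNS(=O)(=O)c1ccccc1[N+](=O)[O-])CCCCCCCCl | intermediate
22 | (S)-3-methyl-1-[(2-nitrophenyl)sulfonyl]azecane | C[C@H]1CCCCCCCN(S(=O)(=O)c2ccccc2[N+](=O)[O-])C1 | intermediate
23 | (S)-3-methylazecane | C[C@H]1CCCCCCCNC1 | intermediate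
24 | 1-bromo-3-chloropropane | ClCCCBr | starting material
25 | (S)-1-(3-chloropropyl)-3-methylazecane | C[C@H]1CCCCCCCN(CCCCl)C1 | intermediate
26 | sodium 3,4-bis(7,8-dimethoxyquinolin-5-yl)pyrrol-1-ide | [Na+].c1c(-c2cc(OC)c(OC)c3ncccc23)c(-c2cc(OC)c(OC)c3ncccc23)c[n-]1 | intermediate
27 | (S)-1-{3-[3,4-bis(7,8-dimethoxyquinolin-5-yl)-1H-pyrrol-1-yl]propyl}-3-methylazecane | C[C@H]1CCCCCCCN(CCCn2cc(-c3cc(OC)c(OC)c4ncccc34)c(-c3cc(OC)c(OC)c4ncccc34)c2)C1 | intermediate
28 | 5,5'-(1-{3-[(3S)-3-methylazecan-1-yl]propyl}-1H-pyrrole-3,4-diyl)bis(quinoline-7,8-diol) | C[C@H]1CCCCCCCN(CCCn2cc(-c3cc(O)c(O)c4ncccc34)c(-c3cc(O)c(O)c4ncccc34)c2)C1 | target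

Total step count: 15.
Longest linear sequence: 8 steps. The core branch runs step 1 or 2, then 3–7, 14 and 15; the amine branch, steps 8–13, 14 and 15, is equally long.

Steps most likely to fail

1. Step 6.
- What may go wrong: the excited arms may decay through other channels, namely bonding of a pyrrole alpha carbon to an alkene terminus or cycloaddition between the two neighbouring alkenes. Closure at a carbon flanked by a methoxy group may be slow. The reaction may also stall after the first ring, because the new quinoline competes for light.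
- Fallback: use known chemistry and bring in finished quinolines instead of building them late.
 - Commercial 2,3-dimethoxyaniline is taken through a Skraup reaction (glycerol, H2SO4, sodium 3-nitrobenzenesulfonate, 130 °C) to 7,8-dimethoxyquinoline F2.
 - F2 is brominated para to the C8 oxygen (NBS, MeCN) to 5-bromo-7,8-dimethoxyquinoline F3.
 - Compound 2 is converted by twofold Miyaura borylation (B2pin2, PdCl2(dppf), KOAc, dioxane) into 1-(triisopropylsilyl)-3,4-bis(pinacolboryl)pyrrole F1.
 - A double Suzuki–Miyaura coupling of F1 with F3 (Pd(OAc)2, SPhos, K3PO4) completes the core.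
- This fallback sets out from 2 and rejoins the route at 13.

2. Step 11.
- What may go wrong: intermolecular alkylation may outrun the transannularly strained ten-membered closure and lead to oligomerisation.
- Fallback: close a C=C bond instead of the C–N bond.
 - Compound 15 is coupled with but-3-enylmagnesium bromide (Li2CuCl4 catalysis) to (S)-2-methylhept-6-en-1-ol F4.
 - But-3-en-1-amine and 2-nitrobenzenesulfonyl chloride give N-(but-3-en-1-yl)-2-nitrobenzenesulfonamide F5.
 - A Fukuyama–Mitsunobu reaction of F4 with F5 gives (S)-N-(but-3-en-1-yl)-N-(2-methylhept-6-en-1-yl)-2-nitrobenzenesulfonamide F6.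
 - Ring-closing metathesis (second-generation Grubbs catalyst, dilute CH2Cl2, reflux) gives (3S)-3-methyl-1-[(2-nitrophenyl)sulfonyl]-1,2,3,4,5,6,9,10-octahydroazecine F7, whose alkene geometry is irrelevant.
 - Diimide (TsNHNH2, NaOAc, aqueous DME, reflux) saturates the alkene without touching the nitro group.
- This fallback sets out from 15 and rejoins the route at 22.

3. Step 15.
- What may go wrong: ether cleavage may stay incomplete because the three basic nitrogens sequester the Lewis acid. The liberated catechols may be lost to air oxidation while the amphoteric product is separated from boron and bromide residues.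
- Fallback: move the demethylation to an earlier, simpler stage and unmask last under neutral conditions.
 - Compound 14 is demethylated (BBr3, CH2Cl2) to 5,5'-(1H-pyrrole-3,4-diyl)bis(quinoline-7,8-diol) F8.
 - F8 is benzylated crude (BnBr, K2CO3, DMF) to 3,4-bis[7,8-bis(benzyloxy)quinolin-5-yl]-1H-pyrrole F9.
 - N-alkylation with 25 under the conditions of step 14 gives (S)-1-(3-{3,4-bis[7,8-bis(benzyloxy)quinolin-5-yl]-1H-pyrrol-1-yl}propyl)-3-methylazecane F10.
 - Hydrogenolysis (H2, 1 atm, Pd/C, EtOAc–MeOH) followed by filtration under argon releases the product.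
- This fallback sets out from 14 and rejoins the route at 28.

Further compounds
F1 | step 6 | 1-(triisopropylsilyl)-3,4-bis(4,4,5,5-tetramethyl-1,3,2-dioxaborolan-2-yl)-1H-pyrrole | CC(C)[Si](C(C)C)(C(C)C)n1cc(B2OC(C)(C)C(C)(C)O2)c(B2OC(C)(C)C(C)(C)O2)c1
F2 | step 6 | 7,8-dimethoxyquinoline | COc1ccc2cccnc2c1OC
F3 | step 6 | 5-bromo-7,8-dimethoxyquinoline | COc1cc(Br)c2cccnc2c1OC
F4 | step 11 | (S)-2-methylhept-6-en-1-ol | C[C@H](CO)CCCC=C
F5 | step 11 | N-(but-3-en-1-yl)-2-nitrobenzenesulfonamide | C=CCCNS(=O)(=O)c1ccccc1[N+](=O)[O-]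
F6 | step 11 | (S)-N-(but-3-en-1-yl)-N-(2-methylhept-6-en-1-yl)-2-nitrobenzenesulfonamide | C[C@H](CN(CCC=C)S(=O)(=O)c1ccccc1[N+](=O)[O-])CCCC=C
F7 | step 11 | (3S)-3-methyl-1-[(2-nitrophenyl)sulfonyl]-1,2,3,4,5,6,9,10-octahydroazecine (alkene geometry undefined) | C[C@H]1CCCC=CCCN(S(=O)(=O)c2ccccc2[N+](=O)[O-])C1
F8 | step 15 | 5,5'-(1H-pyrrole-3,4-diyl)bis(quinoline-7,8-diol) | c1c(-c2cc(O)c(O)c3ncccc23)c(-c2cc(O)c(O)c3ncccc23)c[nH]1
F9 | step 15 | 3,4-bis[7,8-bis(benzyloxy)quinolin-5-yl]-1H-pyrrole | c1c(-c2cc(OCc3ccccc3)c(OCc3ccccc3)c3ncccc23)c(-c2cc(OCc3ccccc3)c(OCc3ccccc3)c3ncccc23)c[nH]1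
F10 | step 15 | (S)-1-(3-{3,4-bis[7,8-bis(benzyloxy)quinolin-5-yl]-1H-pyrrol-1-yl}propyl)-3-methylazecane | C[C@H]1CCCCCCCN(CCCn2cc(-c3cc(OCc4ccccc4)c(OCc4ccccc4)c4ncccc34)c(-c3cc(OCc4ccccc4)c(OCc4ccccc4)c4ncccc34)c2)C1
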